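At late times the green and violet runs stand still with substrate unused: at 2.50 min the green run reads 25.3% target beside 74.9% substrate, and the violet run reads 41.8% beside 57.9%.

| setting | green | violet | Friday's | Wednesday's |
|---|---|---|---|---|
| substrate | 5 mM | 5 mM | 5.0 mM | 5.0 mM |
| coupling partner | 5 mM (in portions, 3) | 5 mM (in portions, 3) | 5.00 mM | 5.00 mM (in portions, 3) |
| free catalyst | 0.37 mM | 0.75 mM | 1.2 mM | 0.55 mM |
| remark | run made earlier; portions every 3.0 s | run made earlier; portions every 3.0 s | everything together at the start | the portions of coupling partner follow each other after 3.0 s, the first at the start |
| time |  |  | 2.5 min | 2.5 min |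

| run | time / min | target / % | substrate / % |
|---|---|---|---|
| green | 0.333 | 21.2 | 76.3 |
| green | 0.833 | 25.5 | 75.0 |
| green | 1.50 | 25.2 | 74.5 |
| green | 2.50 | 25.3 | 74.9 |
| violet | 0.333 | 38.2 | 59.4 |
| violet | 0.833 | 41.4 | 58.2 |
| violet | 1.50 | 42.0 | 58.1 |
| violet | 2.50 | 41.8 | 57.9 |

(scatter of a reading: 0.3 percentage points)

- what may be going on: catalyst intermediate B -> by-product + catalyst intermediate C; substrate + catalyst intermediate A -> catalyst intermediate B; coupling partner -> decomposed reagent; coupling partner + free catalyst <-> catalyst intermediate A; catalyst intermediate A + target -> spent catalyst; catalyst intermediate C -> free catalyst + target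

- the winner by amount of target, in percent of the substrate charged; "neither" if no more than 2 percentage points parts them (Friday's / Wednesday's / neither)
- how much target is there at the end, in percent of the substrate charged: Friday's
- how much target is there at the end, in percent of the substrate charged: Wednesday's

Two people dispute why the runs stop. The first says the coupling partner is lost: it decomposes first-order while catalyst captures it at a rate proportional to catalyst and partner. Dividing one rate by the other removes time and partner, so ρ, target made per partner decomposed, should grow in proportion to the catalyst charge c. With equal charges of substrate and partner, a final yield y gives ρ = y/(1 − y). The readings give ρ/c = 0.915 mM⁻¹ for green and 0.958 mM⁻¹ for violet. Their mean is 0.936 mM⁻¹, and this g, a selectivity factor per mM of catalyst charged, gives y = gc/(1 + gc). That is 34.0% for Wednesday's and 52.9% for Friday's.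

The second says target kills the catalyst: catalyst intermediate A meets target and becomes spent catalyst, in competition with its turnover through substrate. Dividing these two rates removes time and catalyst intermediate A, so catalyst lost per target made grows with target, and to lowest order in y the catalyst is used up at a yield proportional to √(c/S), with S the substrate charge. The readings give b = y/√(c/S) = 0.930 for green and 1.08 for violet, a wider spread than the first's. Their mean 1.00 gives 33.3% for Wednesday's, close to the first's figure, and 49.2% for Friday's, less than the first's figure.

The forecast sides with the first: “Competition between first-order partner decomposition and catalysed coupling fits better”. It names Friday's the winner, with 33.8% (32% to 35.5%) for Wednesday's. For Friday's it gives 49% (42% to 55%), below the first view's figure, shaded for the single charge.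

The simulation gives 50.9% for Friday's and 33.7% for Wednesday's, so Friday's wins, and the figure for Friday's lies between those of the two views .

    catalyst intermediate B → by-product + catalyst intermediate C (k = 0.290 s⁻¹)
    substrate + catalyst intermediate A → catalyst intermediate B (k = 10000 L mol⁻¹ s⁻¹)
    coupling partner → decomposed reagent (k = 0.140 s⁻¹)
    coupling partner + free catalyst ⇌ catalyst intermediate A (K = 530 L mol⁻¹, k = 280 L mol⁻¹ s⁻¹)
    catalyst intermediate A + target → spent catalyst (k = 23.0 L mol⁻¹ s⁻¹)
    catalyst intermediate C → free catalyst + target (k = 77.0 s⁻¹)

In Friday's, capture had done half of its turnover by 2.27 s, while decomposition ran with a half-life of 0.083 min. By 1.25 min Friday's held 0% coupling partner, 2.45 mM decomposed reagent, 99.9% free catalyst and 0.113% spent catalyst, which is the first view's picture, and its result gives g = 0.864 mM⁻¹.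

Take the neighbour of Friday's with 2.0 mM substrate: g promises 2.65 mM of captured partner, more than that substrate, which makes substrate the limiting reagent. It gives 95.0% target with 0% substrate left, and spent catalyst reaches 8.26% against 0.113% in Friday's, which is the second view's region.

Readings and results are simulated from invented constants, and the scatter is random.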